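Start with an easy subtraction. The protic impurity is 30.0% of the starting material, so quenching one to one would leave 70.0% for products, and target in the birch run stalls lower, at 65.1%. The flask asked about is this same flask, followed further.

| flask | starting material | protic impurity | remark | time |
|---|---|---|---|---|
| birch | 0.30 M | 0.090 M | the very flask that is asked about, followed so far |  |
| flask | 0.30 M | 0.0900 M |  | 15 h |

birch run (percent of the starting material charged)

| time / h | isomer of the product / % | target / % |
|---|---|---|
| 0.333 | 0 | 6.2 |
| 1.00 | 0.4 | 27.9 |
| 1.50 | 0.4 | 41.0 |
| 2.50 | 0.5 | 56.4 |
| 4.00 | 0.7 | 64.0 |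
| 5.00 | 1.2 | 64.6 |
| 6.00 | 1.0 | 65.1 |

(each reading ± 0.3 percentage points)

- the analysis behind the earlier runs scatters by 0.3 percentage points, standard deviation

* share of isomer of the product in isomer of the product plus target at 15 min
* share of isomer of the product in isomer of the product plus target at 2.0 h
* share of isomer of the product in isomer of the product plus target at 15 h

If target and isomer of the product both form from the same species, each first order in it and neither running back, that concentration cancels from their ratio. So you can read the ratio directly. Pool the readings from 1.00 h to 2.50 h into the early share, isomer over isomer plus target, 1.03%. My estimate takes this for 15 min and 2.0 h.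

The last two readings pooled give a late share of 1.67% at a mean time of 5.50 h. Counting the drift from 1.50 h and running it straight to 15 h:

1.03% + (1.67% − 1.03%) × (15 h − 1.50 h) / (5.50 h − 1.50 h) = 3.19%

The weak link is that late share: it rests on two isomer readings of 1.2% and 1.0%, each scattered by 0.3 percentage points. Adding the reading at 4.00 h gives 1.48% at a mean time of 5.00 h:

1.03% + (1.48% − 1.03%) × (15 h − 1.50 h) / (5.00 h − 1.50 h) = 2.76%

I commit to that figure.

The forecast gave 0.9% at 15 min, 0.9% at 2.0 h and 3% at 15 h, slightly different from my numbers, on the ground that the late rise “hints at slow conversion of target to isomer”.

The flask gives 1.04%, 1.14% and 2.47%, so the forecast held within its margins.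

    starting material + protic impurity → quenched substrate (k = 0.270 M⁻¹ min⁻¹)
    intermediate ⇌ isomer of the product (K = 2.90, k = 2.80 × 10⁻⁴ min⁻¹)
    starting material → intermediate (k = 0.0170 min⁻¹)
    intermediate ⇌ target (K = 14.0, k = 0.0270 min⁻¹)

In this flask, by the forward rate of each step alone, the intermediate goes to target 96 times as fast as to isomer of the product at 0.558 h, and 96 times at 15.0 h, a selectivity factor that corresponds to a share of 1.03%, beside the flask's 1.04% at 15 min. The neighbour flask with 0.51 M of starting material gives 1.14% at 2.0 h, beside the early share of 1.03% read from the birch run, and 2.46% at 15 h, with target at 75.2%.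

All runs stem from a simulated flask for substances that don't exist, and the scatter is random.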